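**Plan** (ring numbering: C-1 = ester carbon, C-2 = side-chain carbon, C-5(Me)=C-6, C-9 = methylidene carbon)
1. Retrosynthesis: the acetate and silyl ethers go first; then the C-3–C-4 ring bond is cut; then the C-1–C-2 bond; last the ester C–O bond between a geranic acid derivative (fragment 2) and a divinyl carbinol (fragment 1).
2. Enabling feature: C-4 is the primary CH2 terminus of the C-4/C-5(Me)/C-6 allyl unit, and C-3 is the one ring CH2 without function next to C-2. C-4 can therefore be the free end of a π-allylpalladium unit, and C-3 can carry a nitro group that makes it a soft carbanion and is removed afterwards.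
3. Forward: fragment 1 by cross-metathesis and asymmetric alkenylzinc addition; fragment 2 from geranyl acetate, with a tert-butyl carbonate at the future C-4 as leaving group; esterification; Ireland–Claisen rearrangement forms C-1–C-2.
4. Then the CH2OPMB arm on C-2 becomes CH2NO2, palladium-catalysed nitronate allylation closes the nine-membered ring (the only ring), and denitration, desilylation and acetylation follow.
5. Stereochemistry: the carbinol centre comes from catalyst control; the chair Ireland–Claisen step transfers it to C-1 (R) and C-2 (S) and fixes the (2Z) side-chain olefin; the (5E) ring olefin is carried from geranyl acetate and the (4E) olefin comes from syn-hydroboration.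

Key step: step 17

Assumption: (−)-MIB is taken to steer the alkenylzinc reagent to the Si face of enal 5, as it does in dialkylzinc additions to aldehydes; if the sense proves opposite, (+)-MIB is used in step 5.

Step 1
Reactants: 1 2-methylidenepropane-1,3-diol
Product: 2 mono-TBS ether of the diol
Conditions: NaH (1.0 equiv), THF, 0 °C; TBSCl (1.0 equiv)
Reagents that add atoms: tert-butyldimethylsilyl chloride, CC(C)(C)[Si](C)(C)Cl
Why: Monosilylation of the symmetrical diol through its monosodium alkoxide, whose low solubility should limit bis-silylation.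

Step 2
Reactants: 2 mono-TBS ether of the diol
Product: 3 2-(silyloxymethyl)acrolein
Conditions: MnO2, CH2Cl2, rt
Reagents that add atoms: none
Why: MnO2 oxidises allylic alcohols selectively to enals and leaves the silyl ether alone.

Step 3
Reactants: 3 2-(silyloxymethyl)acrolein; 4 allyl 4-methoxybenzyl ether
Product: 5 (E)-enal
Conditions: second-generation Hoveyda–Grubbs catalyst (5 mol %), 4 (3 equiv), CH2Cl2, 40 °C
Reagents that add atoms: none
Why: Olefin cross-metathesis of a 2-substituted acrolein with a terminal allyl ether, as known for methacrolein, should give the trisubstituted enal under thermodynamic control as the (E)-isomer (CHO trans to CH2OPMB).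

Step 4
Reactants: 6 2-methylbut-3-yn-2-ol
Product: 7 TES ether of the alkynol
Conditions: TESCl, imidazole, DMAP (cat.), DMF, rt
Reagents that add atoms: triethylsilyl chloride, CC[Si](Cl)(CC)CC
Why: Silylation of the tertiary propargylic alcohol protects it for the organometallic and enolate steps.

Step 5
Reactants: 7 TES ether of the alkynol; 5 (E)-enal
Product: 10 (3E,5S,6E)-dienol (fragment 1), via alkenylborane 8 (not isolated), via alkenylzinc 9 (not isolated)
Conditions: Cy2BH, toluene, 0 °C to rt; Me2Zn, −78 °C; (−)-MIB (5 mol %), then 5, −20 to 0 °C; aq. NH4Cl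
Reagents that add atoms: none
Why: Syn-hydroboration of the terminal alkyne gives the (E)-alkenylborane, boron-to-zinc exchange gives the alkenylzinc reagent, and its amino-alcohol-catalysed 1,2-addition to the enal (asymmetric alkenylzinc addition) should set the (5S) carbinol by catalyst-controlled Si-face attack.

Step 6
Reactants: 11 geranyl acetate
Product: 12 (2E,6E)-8-hydroxygeranyl acetate
Conditions: SeO2 (cat.), t-BuOOH, salicylic acid (cat.), CH2Cl2, rt
Reagents that add atoms: tert-butyl hydroperoxide, CC(C)(C)OO
Why: Riley oxidation (ene reaction, then [2,3]-sigmatropic shift) attacks the electron-rich terminal trisubstituted olefin at its (E)-methyl group, while the olefin next to the acetate is deactivated.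

Step 7
Reactants: 12 (2E,6E)-8-hydroxygeranyl acetate
Product: 13 tert-butyl carbonate acetate
Conditions: Boc2O, DMAP (cat.), MeCN, 0 °C to rt
Reagents that add atoms: di-tert-butyl dicarbonate, CC(C)(C)OC(=O)OC(=O)OC(C)(C)C
Why: DMAP-catalysed O-acylation of the primary allylic alcohol gives the mixed carbonate that later serves as a base-releasing leaving group.

Step 8
Reactants: 13 tert-butyl carbonate acetate
Product: 14 carbonate allylic alcohol
Conditions: K2CO3 (cat.), MeOH, 0 °C
Reagents that add atoms: none
Why: Methoxide transesterification should cleave the acetate much faster than the hindered tert-butyl carbonate.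

Step 9
Reactants: 14 carbonate allylic alcohol
Product: 15 carbonate enal
Conditions: MnO2, CH2Cl2, rt
Reagents that add atoms: none
Why: MnO2 oxidation of the allylic alcohol gives the (E)-enal without olefin isomerisation.

Step 10
Reactants: 15 carbonate enal
Product: 16 (2E,6E)-8-(Boc-oxy)geranic acid (fragment 2)
Conditions: NaClO2, NaH2PO4, 2-methyl-2-butene, t-BuOH/H2O, 0 °C to rt
Reagents that add atoms: sodium chlorite, [Na+].[O-]Cl=O
Why: Pinnick oxidation converts the enal into the acid under buffered conditions, with 2-methyl-2-butene scavenging hypochlorite so that both trisubstituted olefins and the carbonate survive.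

Step 11
Reactants: 10 (3E,5S,6E)-dienol (fragment 1); 16 (2E,6E)-8-(Boc-oxy)geranic acid (fragment 2)
Product: 17 (5S)-allylic geranate ester
Conditions: EDC·HCl, DMAP, CH2Cl2, 0 °C to rt
Reagents that add atoms: none
Why: Steglich esterification acylates the secondary carbinol with retention at C-5; the tertiary oxygen is silylated and cannot compete.

Step 12
Reactants: 17 (5S)-allylic geranate ester
Product: 20 (2R,3S,4Z,6E)-acid, via silyl ketene acetal 18 (not isolated), via trimethylsilyl ester 19 (not isolated)
Conditions: LiN(iPr)2 (LDA), THF/DMPU, −78 °C; TMSCl, Et3N; −78 to 50 °C; aq. citric acid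
Reagents that add atoms: none
Why: Ireland–Claisen rearrangement of an ester dienolate: the methyl group syn to the carbonyl of the s-cis enoate should be deprotonated to give the (Z)-silyl ketene acetal (OSi cis to the vinyl substituent), which rearranges through a chair with the dienyl group at C-5 equatorial, so that the (5S) carbinol and the (6E) olefin of 10 are translated into C-2 (R), C-3 (S) and the (4Z) olefin, while the other allyl arm is blocked by the fully substituted carbon at its terminus.

Step 13
Reactants: 20 (2R,3S,4Z,6E)-acid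
Product: 21 methyl ester
Conditions: TMSCHN2, toluene/MeOH, 0 °C
Reagents that add atoms: (trimethylsilyl)diazomethane, C[Si](C)(C)C=[N+]=[N-]
Why: O-Methylation of the acid by the diazomethane equivalent needs no base, so the epimerisable C-2 centre (α to the ester and allylic) is not disturbed.

Step 14
Reactants: 21 methyl ester
Product: 22 primary alcohol (3-hydroxymethyl)
Conditions: DDQ, CH2Cl2/pH 7 buffer, 0 °C; crude product used at once
Reagents that add atoms: none
Why: DDQ cleaves the electron-rich PMB ether oxidatively through a benzylic oxocarbenium ion and leaves silyl ethers, carbonate and olefins alone; the γ-hydroxy ester is carried on at once to forestall lactonisation.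

Step 15
Reactants: 22 primary alcohol (3-hydroxymethyl)
Product: 23 primary iodide (3-iodomethyl)
Conditions: PPh3, I2, imidazole, CH2Cl2, 0 °C
Reagents that add atoms: iodine, II
Why: Garegg–Samuelsson iodination converts the primary alcohol through its alkoxyphosphonium salt into the iodide by SN2 displacement under nearly neutral conditions.

Step 16
Reactants: 23 primary iodide (3-iodomethyl)
Product: 24 nitroalkane (3-nitromethyl)
Conditions: NaNO2, phloroglucinol, DMF, rt
Reagents that add atoms: sodium nitrite, [Na+].[O-]N=O
Why: Kornblum nitrite displacement: SN2 attack of the ambident nitrite through nitrogen on the primary iodide gives the nitroalkane, and phloroglucinol intercepts the nitrite ester by-product before it can nitrosate the product.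

Step 17
Reactants: 24 nitroalkane (3-nitromethyl)
Product: 25 nine-membered nitro ester (C-3 epimers)
Conditions: Pd2(dba)3·CHCl3 (5 mol %), PPh3 (40 mol %), THF, 50 °C, syringe-pump addition to 0.002 M
Reagents that add atoms: none
Why: Zerovalent palladium ionises the allylic tert-butyl carbonate with loss of CO2 to a syn-π-allylpalladium cation (divalent palladium) and tert-butoxide, which deprotonates only the nitromethylene group (far more acidic than the ester α-hydrogen); the nitronate carbon then attacks the allyl terminus anti to the metal and releases zerovalent palladium. The closest known reaction type is the Tsuji–Trost allylation of nitroalkane nitronates and its intramolecular use for medium and large carbocycles with stabilised carbanions. The nine-membered ring closes by attack on the distal CH2 terminus (C-4), so that all three allyl carbons become ring members (the endo mode of allyl cyclisation); attack on the proximal substituted terminus would be the exo mode and give a seven-membered ring bearing an isopropenyl group. The only new stereocentre, the nitro-bearing C-3, is not controlled and need not be, because it is erased in step 18; C-1 and C-2 are untouched because no base stronger than the nitronate persists. The step needs distal over proximal attack, which the unhindered primary terminus of the 1,2-disubstituted allyl unit should secure, and retention of the (E)-olefin, which the syn-allyl complex formed from the (E)-carbonate should secure if it is captured before syn/anti exchange. It also needs ring closure over oligomerisation, which slow addition at high dilution should secure.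

Step 18
Reactants: 25 nine-membered nitro ester (C-3 epimers)
Product: 26 nine-membered bis-silyl ether ester
Conditions: Bu3SnH, AIBN, toluene, 110 °C
Reagents that add atoms: none
Why: Radical-chain denitration: Bu3Sn• adds to a nitro oxygen, β-scission releases the secondary C-3 radical, and this abstracts hydrogen from Bu3SnH; no olefin is placed for a 5-exo or 6-exo cyclisation of that radical.

Step 19
Reactants: 26 nine-membered bis-silyl ether ester
Product: 27 diol
Conditions: HF·pyridine, pyridine, THF, 0 °C to rt
Reagents that add atoms: none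
Why: Fluoride cleaves the primary TBS and tertiary TES ethers under pyridine-buffered, non-basic conditions, which spares the epimerisable C-1 ester centre and the acid-sensitive tertiary dienyl alcohol.

Step 20
Reactants: 27 diol
Product: 28 target (CNP0176502.1)
Conditions: Ac2O (1.1 equiv), pyridine, CH2Cl2, 0 °C
Reagents that add atoms: acetic anhydride, CC(=O)OC(C)=O
Why: Acylation of the unhindered primary allylic alcohol is far faster than that of the tertiary alcohol, so one equivalent of Ac2O without DMAP should give the monoacetate.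

**Compound list**
1 | 2-methylidenepropane-1,3-diol | C=C(CO)CO | starting material
2 | 2-{[(tert-butyldimethylsilyl)oxy]methyl}prop-2-en-1-ol | C=C(CO)CO[Si](C)(C)C(C)(C)C | intermediate
3 | 2-{[(tert-butyldimethylsilyl)oxy]methyl}prop-2-enal | C=C(C=O)CO[Si](C)(C)C(C)(C)C | intermediate
4 | allyl 4-methoxybenzyl ether | C=CCOCc1ccc(OC)cc1 | starting material
5 | (2E)-2-{[(tert-butyldimethylsilyl)oxy]methyl}-4-[(4-methoxybenzyl)oxy]but-2-enal | O=C/C(CO[Si](C)(C)C(C)(C)C)=C/COCc1ccc(OC)cc1 | intermediate
6 | 2-methylbut-3-yn-2-ol | C#CC(C)(C)O | starting material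
7 | triethyl[(2-methylbut-3-yn-2-yl)oxy]silane | C#CC(C)(C)O[Si](CC)(CC)CC | intermediate
8 | dicyclohexyl{(E)-3-methyl-3-[(triethylsilyl)oxy]but-1-en-1-yl}borane (formed in the flask) | CC[Si](CC)(CC)OC(C)(C)/C=C/B(C1CCCCC1)C1CCCCC1 | intermediate
9 | methyl{(E)-3-methyl-3-[(triethylsilyl)oxy]but-1-en-1-yl}zinc (formed in the flask) | CC[Si](CC)(CC)OC(C)(C)/C=C/[Zn]C | intermediate
10 | (3E,5S,6E)-6-{[(tert-butyldimethylsilyl)oxy]methyl}-8-[(4-methoxybenzyl)oxy]-2-methyl-2-[(triethylsilyl)oxy]octa-3,6-dien-5-ol | CC[Si](CC)(CC)OC(C)(C)/C=C/[C@H](O)/C(CO[Si](C)(C)C(C)(C)C)=C/COCc1ccc(OC)cc1 | intermediate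
11 | geranyl acetate, (2E)-3,7-dimethylocta-2,6-dien-1-yl acetate | CC(C)=CCC/C(C)=C/COC(C)=O | starting material
12 | (2E,6E)-8-hydroxy-3,7-dimethylocta-2,6-dien-1-yl acetate | OC/C(C)=C/CC/C(C)=C/COC(C)=O | intermediate
13 | (2E,6E)-8-[(tert-butoxycarbonyl)oxy]-3,7-dimethylocta-2,6-dien-1-yl acetate | CC(C)(C)OC(=O)OC/C(C)=C/CC/C(C)=C/COC(C)=O | intermediate
14 | tert-butyl (2E,6E)-8-hydroxy-2,6-dimethylocta-2,6-dien-1-yl carbonate | CC(C)(C)OC(=O)OC/C(C)=C/CC/C(C)=C/CO | intermediate
15 | tert-butyl (2E,6E)-2,6-dimethyl-8-oxoocta-2,6-dien-1-yl carbonate | CC(C)(C)OC(=O)OC/C(C)=C/CC/C(C)=C/C=O | intermediate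
16 | (2E,6E)-8-[(tert-butoxycarbonyl)oxy]-3,7-dimethylocta-2,6-dienoic acid | CC(C)(C)OC(=O)OC/C(C)=C/CC/C(C)=C/C(=O)O | intermediate
17 | (3E,5S,6E)-6-{[(tert-butyldimethylsilyl)oxy]methyl}-8-[(4-methoxybenzyl)oxy]-2-methyl-2-[(triethylsilyl)oxy]octa-3,6-dien-5-yl (2E,6E)-8-[(tert-butoxycarbonyl)oxy]-3,7-dimethylocta-2,6-dienoate | CC(C)(C)OC(=O)OC/C(C)=C/CC/C(C)=C/C(=O)O[C@@H](/C=C/C(C)(C)O[Si](CC)(CC)CC)/C(CO[Si](C)(C)C(C)(C)C)=C/COCc1ccc(OC)cc1 | intermediate
18 | (1Z)-O-trimethylsilyl ketene acetal of 17, CH2=C(R)–CH=C(OSiMe3)(OR′) with OSi cis to the vinyl group (formed in the flask) | C=C(CC/C=C(\C)COC(=O)OC(C)(C)C)/C=C(\O[Si](C)(C)C)O[C@@H](/C=C/C(C)(C)O[Si](CC)(CC)CC)/C(CO[Si](C)(C)C(C)(C)C)=C/COCc1ccc(OC)cc1 | intermediate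
19 | trimethylsilyl ester of acid 20 (formed in the flask) | C=C(CC/C=C(\C)COC(=O)OC(C)(C)C)[C@H](C(=O)O[Si](C)(C)C)[C@H](COCc1ccc(OC)cc1)/C(CO[Si](C)(C)C(C)(C)C)=C/C=C/C(C)(C)O[Si](CC)(CC)CC | intermediate
20 | (2R,3S,4Z,6E)-2-[(5E)-7-[(tert-butoxycarbonyl)oxy]-6-methylhepta-1,5-dien-2-yl]-4-{[(tert-butyldimethylsilyl)oxy]methyl}-3-{[(4-methoxybenzyl)oxy]methyl}-8-methyl-8-[(triethylsilyl)oxy]nona-4,6-dienoic acid | C=C(CC/C=C(\C)COC(=O)OC(C)(C)C)[C@H](C(=O)O)[C@H](COCc1ccc(OC)cc1)/C(CO[Si](C)(C)C(C)(C)C)=C/C=C/C(C)(C)O[Si](CC)(CC)CC | intermediate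
21 | methyl ester of 20, methyl (2R,3S,4Z,6E)-…-3-{[(4-methoxybenzyl)oxy]methyl}-…nona-4,6-dienoate | C=C(CC/C=C(\C)COC(=O)OC(C)(C)C)[C@H](C(=O)OC)[C@H](COCc1ccc(OC)cc1)/C(CO[Si](C)(C)C(C)(C)C)=C/C=C/C(C)(C)O[Si](CC)(CC)CC | intermediate
22 | as 21 with 3-(hydroxymethyl) in place of the PMB ether, (2R,3S,4Z,6E) | C=C(CC/C=C(\C)COC(=O)OC(C)(C)C)[C@H](C(=O)OC)[C@H](CO)/C(CO[Si](C)(C)C(C)(C)C)=C/C=C/C(C)(C)O[Si](CC)(CC)CC | intermediate
23 | as 21 with 3-(iodomethyl), (2R,3S,4Z,6E) | C=C(CC/C=C(\C)COC(=O)OC(C)(C)C)[C@H](C(=O)OC)[C@H](CI)/C(CO[Si](C)(C)C(C)(C)C)=C/C=C/C(C)(C)O[Si](CC)(CC)CC | intermediate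
24 | as 21 with 3-(nitromethyl), (2R,3S,4Z,6E) | C=C(CC/C=C(\C)COC(=O)OC(C)(C)C)[C@H](C(=O)OC)[C@H](C[N+](=O)[O-])/C(CO[Si](C)(C)C(C)(C)C)=C/C=C/C(C)(C)O[Si](CC)(CC)CC | intermediate
25 | methyl (1R,2S,5E)-2-[(2Z,4E)-1-[(tert-butyldimethylsilyl)oxy]-6-methyl-6-[(triethylsilyl)oxy]hepta-2,4-dien-2-yl]-5-methyl-9-methylidene-3-nitrocyclonon-5-ene-1-carboxylate (both C-3 epimers) | C=C1CC/C=C(\C)CC([N+](=O)[O-])[C@H](/C(CO[Si](C)(C)C(C)(C)C)=C/C=C/C(C)(C)O[Si](CC)(CC)CC)[C@H]1C(=O)OC | intermediate
26 | methyl (1R,2S,5E)-2-[(2Z,4E)-1-[(tert-butyldimethylsilyl)oxy]-6-methyl-6-[(triethylsilyl)oxy]hepta-2,4-dien-2-yl]-5-methyl-9-methylidenecyclonon-5-ene-1-carboxylate | C=C1CC/C=C(\C)CC[C@H](/C(CO[Si](C)(C)C(C)(C)C)=C/C=C/C(C)(C)O[Si](CC)(CC)CC)[C@H]1C(=O)OC | intermediate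
27 | methyl (1R,2S,5E)-2-[(2Z,4E)-1,6-dihydroxy-6-methylhepta-2,4-dien-2-yl]-5-methyl-9-methylidenecyclonon-5-ene-1-carboxylate | C=C1CC/C=C(\C)CC[C@H](/C(CO)=C/C=C/C(C)(C)O)[C@H]1C(=O)OC | intermediate
28 | methyl (1R,2S,5E)-2-[(2Z,4E)-1-(acetyloxy)-6-hydroxy-6-methylhepta-2,4-dien-2-yl]-5-methyl-9-methylidenecyclonon-5-ene-1-carboxylate | C=C1CC/C=C(\C)CC[C@H](/C(=C/C=C/C(C)(C)O)COC(C)=O)[C@H]1C(=O)OC | target

**Step count:** 20 steps in total. Longest linear sequence: 15 steps (geranyl acetate 11 to 28 through steps 6–10 and 11–20).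

**Steps most likely to fail**

Step 17 (ring closure). What may go wrong: attack of the nitronate at the substituted allyl terminus (seven-membered ring), proton loss from the allyl complex to a triene before the slow medium-ring closure, syn/anti exchange of the allyl complex leading to the (Z)-ring olefin, or oligomerisation. Fallback: the route is left at iodide 23 and the same bond is closed by nickel-catalysed reductive coupling of the primary iodide with the allylic tert-butyl carbonate (NiBr2·glyme, 4,4′-di-tert-butyl-2,2′-bipyridine, zinc dust, DMA, high dilution). This pairing of two electrophilic carbons is established between molecules for alkyl halides and allylic carbonates and couples at the unsubstituted allyl terminus, but it is untested for a nine-membered ring. It would give 26 directly, so 24 and 25 are bypassed and no compound outside the list is made (F0).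

Step 18 (denitration). What may go wrong: slow homolysis of the secondary C–NO2 bond at 110 °C, during which reversible stannyl-radical addition can isomerise the strained (E)-ring olefin or the diene. Fallback: from 25, a Nef reaction through the nitronate (NaOMe, then buffered TiCl3/NH4OAc) would give the C-3 ketone F1. Condensation with TsNHNH2 would give the tosylhydrazone F2, and reduction with catecholborane followed by NaOAc·3H2O would remove the function and return to 26.

Step 5 (asymmetric alkenylation). What may go wrong: poor facial selectivity because the ether oxygens of enal 5 bind zinc and open a ligand-free addition, or incomplete boron-to-zinc exchange of the hindered alkenylborane. Fallback: from 5 and 7, ProPhenol/Me2Zn-catalysed zinc alkynylide addition (ligand enantiomer chosen for the (5S) carbinol) would give the propargylic alcohol F3. Hydroxyl-directed trans-hydroalumination with sodium bis(2-methoxyethoxy)aluminium dihydride at −20 °C would then give 10.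

**Further compounds**
F0 | step 17 | none | none
F1 | step 18 | methyl (1R,2S,5E)-2-[(2Z,4E)-1-[(tert-butyldimethylsilyl)oxy]-6-methyl-6-[(triethylsilyl)oxy]hepta-2,4-dien-2-yl]-5-methyl-9-methylidene-3-oxocyclonon-5-ene-1-carboxylate | C=C1CC/C=C(\C)CC(=O)[C@H](/C(CO[Si](C)(C)C(C)(C)C)=C/C=C/C(C)(C)O[Si](CC)(CC)CC)[C@H]1C(=O)OC
F2 | step 18 | 4-methylbenzenesulfonylhydrazone of ketone F1 | C=C1CC/C=C(\C)CC(=NNS(=O)(=O)c2ccc(C)cc2)[C@H](/C(CO[Si](C)(C)C(C)(C)C)=C/C=C/C(C)(C)O[Si](CC)(CC)CC)[C@H]1C(=O)OC
F3 | step 5 | (5S,6E)-6-{[(tert-butyldimethylsilyl)oxy]methyl}-8-[(4-methoxybenzyl)oxy]-2-methyl-2-[(triethylsilyl)oxy]oct-6-en-3-yn-5-ol | CC[Si](CC)(CC)OC(C)(C)C#C[C@H](O)/C(CO[Si](C)(C)C(C)(C)C)=C/COCc1ccc(OC)cc1
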